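**Assumption:** Kuwanon C has no stereocentres (both side-chain alkenes carry two identical methyl groups), so the compound is achiral and no stereocontrol is needed.

## Retrosynthetic overview

1. Kuwanon C ⇐ global MOM removal ⇐ C3-prenylation of an 8-prenylflavone through its 3-lithio derivative.
2. Pyranone ring ⇐ 6-endo oxa-Michael closure (O1–C2) of an o-hydroxyaryl ynone; the ynone's C4–C4a bond ⇐ photo-Fries rearrangement (acyl/phenoxyl radical pair) of an aryl 3-arylpropiolate. This is the key step.
3. Aryl ynoate ⇐ 2-prenyl-3,5-bis(MOM-oxy)phenol + 3-[2,4-bis(MOM-oxy)phenyl]propiolic acid.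
4. Both aromatic rings ⇐ resorcinol via one common bis-MOM ether: the A ring gains its third oxygen by Ir C–H borylation/oxidation, then ortho-prenylation; the B ring by iodination and coupling with propiolic acid.
5. Ring order: the A and B rings come intact from resorcinol; only the pyranone (C) ring is built, in the key step.

## Route

**Step 1**
Reactants: 1, resorcinol
Product: 2, 1,3-bis(methoxymethoxy)benzene
Conditions: MOMCl (2.5 equiv), i-Pr2NEt, CH2Cl2, 0 °C → rt
Reagents that add atoms: chloromethyl methyl ether, COCCl
Why: Williamson-type O-alkylation (MOM protection); MOM ethers survive base, organolithiums, Pd and UV light and leave under mild acid that spares prenyl groups.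

**Step 2**
Reactants: 2, 1,3-bis(methoxymethoxy)benzene
Product: 3, 3,5-bis(methoxymethoxy)phenol
Conditions: [Ir(OMe)(cod)]2 (1.5 mol%), dtbpy (3 mol%), B2pin2, THF, 80 °C; then 30% H2O2, aq NaOH, 0 °C → rt (one pot)
Reagents that add atoms: hydrogen peroxide, OO (supplies the phenol oxygen; boron from B2pin2 is not retained)
Why: Sterically controlled Ir-catalysed C–H borylation occurs at C5, the only C–H not ortho to a substituent, and in-pot oxidation of the aryl boronate gives the 1,3,5-trioxygenated A ring.

**Step 3**
Reactants: 3, 3,5-bis(methoxymethoxy)phenol; 4, prenyl bromide (1-bromo-3-methylbut-2-ene)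
Product: 5, 3,5-bis(methoxymethoxy)-2-(3-methylbut-2-en-1-yl)phenol
Conditions: NaH (1.05 equiv), toluene, 0 °C; then 4 (1.0 equiv), rt
Reagents that add atoms: prenyl bromide (4), CC(C)=CCBr
Why: Ortho C-alkylation of a tight sodium phenoxide ion pair in a non-polar solvent (SN2, linear prenyl); the two ortho sites are equivalent and the free OH left between the ring and the prenyl group later becomes O1.

**Step 4**
Reactants: 2, 1,3-bis(methoxymethoxy)benzene
Product: 6, 1-iodo-2,4-bis(methoxymethoxy)benzene
Conditions: NIS (1.05 equiv), MeCN, 0 °C → rt, dark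
Reagents that add atoms: N-iodosuccinimide, O=C1CCC(=O)N1I
Why: Electrophilic aromatic iodination at the position ortho/para to the two alkoxy groups (C4) rather than the hindered C2.

**Step 5**
Reactants: 6, 1-iodo-2,4-bis(methoxymethoxy)benzene; 7, propiolic acid
Product: 8, 3-[2,4-bis(methoxymethoxy)phenyl]prop-2-ynoic acid
Conditions: Pd(PPh3)4 (5 mol%), DBU (2.4 equiv), DMSO, 35 °C; cold citric acid work-up
Reagents that add atoms: propiolic acid (7), C#CC(=O)O
Why: Copper-free Sonogashira-type coupling of an aryl iodide with propiolic acid as its DBU carboxylate; low temperature and absence of Cu suppress decarboxylation.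

**Step 6**
Reactants: 5, 3,5-bis(methoxymethoxy)-2-prenylphenol; 8, 3-[2,4-bis(methoxymethoxy)phenyl]prop-2-ynoic acid
Product: 9, 3,5-bis(methoxymethoxy)-2-(3-methylbut-2-en-1-yl)phenyl 3-[2,4-bis(methoxymethoxy)phenyl]prop-2-ynoate
Conditions: DCC (1.1 equiv), DMAP (10 mol%), CH2Cl2, 0 °C → rt
Reagents that add atoms: none
Why: Steglich esterification, the standard way to make aryl 3-arylpropiolates under neutral conditions.

**Step 7 (key step)**
Reactants: 9, the aryl ynoate
Product: 11, 5,7-bis(methoxymethoxy)-2-[2,4-bis(methoxymethoxy)phenyl]-8-(3-methylbut-2-en-1-yl)-4H-chromen-4-one, formed via non-isolated 10, 1-[2-hydroxy-4,6-bis(methoxymethoxy)-3-(3-methylbut-2-en-1-yl)phenyl]-3-[2,4-bis(methoxymethoxy)phenyl]prop-2-yn-1-one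
Conditions: hν (Hg lamp, Pyrex, λ ≥ 300 nm), degassed MeCN (5 mM), rt; then K2CO3 (2 equiv), 60 °C, same pot
Reagents that add atoms: none
Why: Photo-Fries rearrangement, in which homolysis of the ester O–C(O) bond gives a caged phenoxyl/alkynoyl radical pair (alkynoyl radicals do not decarbonylate) that recombines at the only free ortho carbon to form C4–C4a and the chelated o-hydroxyaryl ynone 10; carbonate then drives 6-endo-dig oxa-Michael closure through the single free phenol, which fixes the prenyl group at C8.

**Step 8**
Reactants: 11, the 8-prenylflavone; 4, prenyl bromide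
Product: 12, 5,7-bis(methoxymethoxy)-2-[2,4-bis(methoxymethoxy)phenyl]-3,8-bis(3-methylbut-2-en-1-yl)-4H-chromen-4-one
Conditions: LDA (1.3 equiv), THF, −78 °C; CuBr·SMe2 (1.3 equiv); then 4 (2 equiv), −78 → 0 °C
Reagents that add atoms: prenyl bromide (4), CC(C)=CCBr
Why: C3 lithiation of the flavone (LDA removes the vinylic C3–H next to the carbonyl, as in the known LDA/I2 3-iodination of alkoxyflavones) followed by copper-mediated allylic substitution, which gives the linear prenyl group.

**Step 9**
Reactants: 12, the tetra-MOM 3,8-diprenylflavone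
Product: 13, Kuwanon C, 2-(2,4-dihydroxyphenyl)-5,7-dihydroxy-3,8-bis(3-methylbut-2-en-1-yl)-4H-chromen-4-one
Conditions: 3 M aq HCl/MeOH (1:4), 50 °C, monitored and stopped at full conversion
Reagents that add atoms: none
Why: Acid-catalysed cleavage of the four MOM acetals under conditions routinely used on prenylated flavonoids, mild enough to avoid cyclisation of the 7-OH onto the 8-prenyl group.

## Compound list

1 | resorcinol | Oc1cccc(O)c1 | starting material
2 | 1,3-bis(methoxymethoxy)benzene | COCOc1cccc(OCOC)c1 | intermediate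
3 | 3,5-bis(methoxymethoxy)phenol | COCOc1cc(O)cc(OCOC)c1 | intermediate
4 | prenyl bromide | CC(C)=CCBr | starting material
5 | 3,5-bis(methoxymethoxy)-2-(3-methylbut-2-en-1-yl)phenol | COCOc1cc(O)c(CC=C(C)C)c(OCOC)c1 | intermediate
6 | 1-iodo-2,4-bis(methoxymethoxy)benzene | COCOc1ccc(I)c(OCOC)c1 | intermediate
7 | propiolic acid | C#CC(=O)O | starting material
8 | 3-[2,4-bis(methoxymethoxy)phenyl]prop-2-ynoic acid | COCOc1ccc(C#CC(=O)O)c(OCOC)c1 | intermediate
9 | 3,5-bis(methoxymethoxy)-2-prenylphenyl 3-[2,4-bis(methoxymethoxy)phenyl]prop-2-ynoate | COCOc1ccc(C#CC(=O)Oc2cc(OCOC)cc(OCOC)c2CC=C(C)C)c(OCOC)c1 | intermediate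
10 | 1-[2-hydroxy-4,6-bis(methoxymethoxy)-3-prenylphenyl]-3-[2,4-bis(methoxymethoxy)phenyl]prop-2-yn-1-one | COCOc1ccc(C#CC(=O)c2c(O)c(CC=C(C)C)c(OCOC)cc2OCOC)c(OCOC)c1 | intermediate (not isolated)
11 | 5,7-bis(methoxymethoxy)-2-[2,4-bis(methoxymethoxy)phenyl]-8-prenyl-4H-chromen-4-one | CC(C)=CCc1c(OCOC)cc(OCOC)c2c(=O)cc(-c3ccc(OCOC)cc3OCOC)oc12 | intermediate
12 | 5,7-bis(methoxymethoxy)-2-[2,4-bis(methoxymethoxy)phenyl]-3,8-diprenyl-4H-chromen-4-one | CC(C)=CCc1c(-c2ccc(OCOC)cc2OCOC)oc2c(CC=C(C)C)c(OCOC)cc(OCOC)c2c1=O | intermediate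
13 | Kuwanon C | CC(C)=CCc1c(-c2ccc(O)cc2O)oc2c(CC=C(C)C)c(O)cc(O)c2c1=O | target

## Summary

Total steps: 9.
Longest linear sequence: 7 (steps 1, 2, 3, 6, 7, 8, 9).

Three steps most likely to fail:

1. **Step 7 (photo-Fries/cyclisation).** Risks are para recombination at C4, cage escape back to phenol 5, other photochemistry of the ynoate or prenyl group, and 5-exo (aurone) closure. Fallback: form C4–C4a by a tethered acyl-radical cyclisation instead. Add phenol 5 to the methyl ester of 8 (oxa-Michael) to give the β-aryloxy acrylate, convert it to the acyl selenide, and cyclise the acyl radical (Bu3SnH/AIBN) onto the only free ortho carbon, so the tether removes the ortho/para issue.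
2. **Step 3 (ortho C-prenylation).** Risks are O-prenylation, para attack and double alkylation. Fallback: O-alkylate 3 with a 1,1-dimethylpropargyl electrophile (Cu catalysis), semi-hydrogenate (Lindlar), and run a thermal aromatic Claisen rearrangement, which delivers the linear prenyl group to the ortho carbon only.
3. **Step 8 (C3 prenylation of the lithioflavone).** Risks are ring-opening of the 3-metallated flavone, SN2′ (reverse-prenyl) transfer and incomplete metalation. Fallback: install the C3 prenyl before ring closure. Stop step 7 at ynone 10, convert it via the Et2NH enaminone to the 1,3-diketone, C-prenylate the diketone (K2CO3, prenyl bromide), and cyclodehydrate during the final acid deprotection.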